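## The problem

Target **40** is a cis-fused hydrindan-2-one (ring A six-membered, ring B five-membered) in which every carbon of ring A is substituted. C4 carries an exocyclic methylene, C5 and C6 carry two different acyloxy groups, C7 carries a 2-(methoxycarbonyl)oxiranyl group, and C3a and C7a carry ring B. Ring B (through C3 and C1), the C7 substituent and the C6 oxygen all lie on one face of ring A; only the C5 oxygen lies on the other. Each new group therefore has to enter cis to a neighbour, against simple approach control, and must be placed by a relay. The C7 centre can be bought and can direct C6 and C5. A temporary carbinol at C4 can hand its configuration to C7a by a sigmatropic shift, and the tether from C7a can then fix C3a. C1 with C1' (an open chain beside the crowded C7a) and the quaternary oxirane carbon lie outside the reach of the ring and need reagent control. Three secondary hydroxyls (C1', C5, C6) bear three different acyl groups, so the oxygens must be told apart from the moment they are made. The β-acetoxy ketone eliminates with base and C1 can epimerise. A free C6 hydroxyl would lactonise onto the carboxyl carbon of the C7 side chain. An ester at C5 is allylic to the C4 methylene and would be ionised by palladium. The feature that opens the structure is that the C4 methylene adjoins the C3a–C3 bond while C3 is α to the C2 ketone: this is the pattern left by a stabilised C3 carbanion adding to the ring end of an allyl cation equivalent that spans the exocyclic carbon, C4 and C3a.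

## Retrosynthesis

Locants are those of the target throughout; the remarks before the steps define them.

**Acyl groups (40 ⇒ 39 ⇒ 38 ⇒ 36 ⇒ 35).** The C1'–O acetyl bond is cut first and the C5–O acyl bond second, which leads to the C5 ether **35**. The acetate is made last because the β-acetoxy ketone is the most base-sensitive unit. The C5 ester (from acid **37**) comes just before it because this allylic ester must not meet palladium. The C6 ester is not cut here: it is carried from an early stage (see below), which removes one protecting group and blocks lactonisation. The forward steps are three mild acylations and two deprotections, all without strong base.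

**Oxiranyl ester (35 ⇒ 34 ⇒ 32 ⇒ 31).** The C8–O and C9–O bonds of the oxirane and the oxidation level of C10 are removed, giving the 2-substituted allylic alcohol **31**. Epoxidising an acrylate at this position would rely on substrate control at a freely rotating side chain. The allylic alcohol instead allows a tartrate-controlled epoxidation that also ignores the C4 methylene, provided the C5 oxygen is an ether. The forward reaction must set one quaternary centre by reagent control and then oxidise a primary alcohol to the ester without acid or base.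

**Ester at C3 (31 ⇒ 30 ⇒ 29).** Putting back a methoxycarbonyl group on C3 gives the β-keto ester **29**. This costs one later dealkoxycarbonylation but turns C3 into a soft nucleophile and keeps enolisation away from C1.

**Ring B (29 ⇒ 28).** The C3–C3a bond is cut with transposition of the alkene, which gives the monocyclic allylic carbonate **28**. Cutting C1–C7a or C2–C3 instead would not use the methylene; cutting inside ring A would leave the all-cis array to open-chain control. The precursor has one ring and one stereocentre fewer. The forward reaction must be C-selective and must attack C3a, not C11, on the face of the C7a tether.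

**Chain end and leaving group (28 ⇒ 27 ⇒ 24 ⇒ 23).** The carbonate C–O bond, the C2–C3 bond (acylation of malonate half ester **25**) and the C11–O bond (allylic oxidation of a methyl group) are cut in turn and lead to acid **23**. The methyl group on C4 then serves as the latent leaving-group carbon, so no extra protected alcohol has to be carried. The oxidation is placed before the β-keto ester exists because SeO2 attacks active methylene groups.

**C1–C1' (23 ⇒ 22 ⇒ 21 ⇒ 18 + 19).** The bond between C1 and C1' is cut as an auxiliary-controlled syn-aldol of imide **18** with acetaldehyde **19**. A rearrangement of a 3-oxybutanoate ester of the ring carbinol would join C1 to C7a and set C1 in one step. It was rejected because the target has the C1 side chain turned towards C7: the ketene acetal would have to place either its silyloxy group or its C1 substituent over the crowded α face, and the tertiary carbinol would first have to be acylated by an acid that readily eliminates. The aldol sets C1 and C1' together and is indifferent to C7a.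

**C7a–C1 (18 ⇒ 16 ⇒ 15 ⇒ 13 + 14).** The C7a–C1 bond is cut as a [3,3] shift of a ketene acetal made from orthoester **14** on the tertiary allylic alcohol **13**. Conjugate addition or alkylation at C7a would enter trans to the C7 group. The sigmatropic shift has no choice of face, needs no acylation of the tertiary alcohol, and returns the alkene to C4=C3a where the key step needs it. The forward reaction must tolerate a hindered tertiary carbinol.

**Carbinol at C4 and ester at C6 (13 ⇒ 11 ⇒ 9 ⇒ 8, with 12).** The C6 acyl bond (acid **12**) and the C4–O bond are cut. The tertiary alcohol **11** comes from the α-epoxide **9** of alkene **8** by selenide opening and selenoxide elimination, a 1,3-transposition that moves the alkene to C3a=C7a. Addition of a carbon nucleophile to a C4 ketone would give the wrong face. The epoxidation is steered to the α face by the axial C5 ether and the free C6 hydroxyl.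

**Oxygens at C5 and C6, and C10 (8 ⇒ 7 ⇒ 5 ⇒ 3 ⇒ 2 ⇒ 1).** The C5–O(PMB) bond is cut as the anti opening of vinyl oxirane **7** at its allylic carbon. The oxirane comes from the trans bromohydrin of the α'-bromo enone **5**, which comes from the silyl ether **3** of 10-hydroxycarvone **2** and so from (R)-carvone **1**. Carvone supplies C7 in the right absolute configuration, all six ring carbons and C11. Direct α'-hydroxylation would give the C6 oxygen trans to C7; the bromide, reduction, closure and opening sequence inverts both centres and leaves the two oxygens differentiated.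

## Roads not taken

**Alternative 1:** Ring A is closed at C5–C6 by a type 2 carbonyl-ene reaction. Me2AlCl activates the C6 aldehyde of cyclopentane A1, the CH2 end of the isopropenyl group on C3a bonds to C6, and a methyl hydrogen moves to oxygen, giving the hydrindane alcohol A2 with the C4 methylene.
- Merits: ring A and the methylene form together with no leaving group, no ester to remove and no transition metal. In atom economy and in the steps after cyclisation this road is better than the chosen one.
- Weak points: A2 has no oxygen at C5, so a late allylic hydroxylation next to the methylene is needed, with C3a and the side-chain alkene as competing sites and a face to control. The C6 carbinol is set in the ene transition state and must come out cis to the C7 group. A1 is an α-branched aldehyde beside an alkenyl group and is prone to epimerise or conjugate under the Lewis acid. A1 also needs C1, C7a, C3a and C7 set on a cyclopentane by open-chain methods.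
- Comparison: the chosen plan has both ring A oxygens in place before ring closure, each derived by relay from the carvone centre.

**Alternative 2:** Ring A is closed at C4–C3a by an Alder-ene cycloisomerisation. [CpRu(MeCN)3]PF6 couples the terminal alkyne of enyne A3 with the ring B alkene C3a=C3 while the hydrogen on C2 migrates, giving A4 with the methylene and a C2 silyl enol ether.
- Merits: the step is fully atom-economic, unmasks the ketone regiospecifically without decarboxylation, and is run with the oxirane and acetate already present. The endgame is shorter than in the chosen plan.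
- Weak points: the alkyne chain of A3 carries C5, C6, C7 and the oxirane carbon as four open-chain stereocentres that have to be built without a ring to relay them. The cationic ruthenium catalyst meets a propargylic ether and an oxirane. The branched mode of coupling and a C2 hydrogen syn to the metal are both required.
- Comparison: the chosen plan accepts two extra steps (carbonate formation and dealkoxycarbonylation) in return for a ring A whose centres are all set on a ring, and for a closure whose ring size and mode are well charted.

**Alternative 3:** Ring A is closed at C4–C5 by a Nozaki–Hiyama–Kishi reaction with cathodic turnover of catalytic CrCl2 and NiCl2. The vinyl iodide on C3a of A5 becomes a vinylchromium species that adds to the C5 aldehyde and gives the C5 alcohol A6.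
- Merits: the closure is convergent and mild, tolerates the ketone, and delivers the C5 hydroxyl free and already distinguished from C6. In this respect it is better than the chosen plan, which needs an ether at C5 and its later removal.
- Weak points: the C5 configuration depends on a Felkin or chelate preference of an α-silyloxy aldehyde inside a forming ring, and that aldehyde can epimerise. The β-acetoxy ketone has to survive reducing metal salts. A5 again needs the C7a, C7, C6 array built on a cyclopentanone without ring relay.
- Comparison: the chosen plan sets C5 by an anti epoxide opening before any ring closure and lets the tether fix the only centre formed in the key step.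

Key step: step 18

## Remarks before the steps

- Naming: every intermediate carries the locants of the target. Ring A is C4, C3a, C7a, C7, C6, C5; ring B adds C1, C2, C3; C1' is the carbinol carbon on C1. C8, C9 and C10 are the central, methylene (later oxirane CH2) and oxygenated carbons of the three-carbon unit on C7; C11 is the carbon on C4.
- Faces: β is the face of ring A that bears H3a, H7a, H7 and H6 in the target; α is the face that bears ring B and the C7 substituent. PMB = 4-methoxybenzyl, TBS = tert-butyldimethylsilyl.
- Assumption: acids **12** and **37** are taken as purchased in geometrically and enantiomerically pure form.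
- C3 of **29** is a labile β-keto ester centre; it is drawn without configuration because it is lost in step 19.

## Route

Step 1
Reactants: 1 (R)-(−)-carvone
Product: 2 (R)-10-hydroxycarvone
Conditions: SeO2 (cat.), t-BuOOH, CH2Cl2, 0 °C to rt
Reagents that add atoms: tert-butyl hydroperoxide (CC(C)(C)OO)
Why: Allylic hydroxylation by the SeO2 ene and [2,3] sequence attacks the methyl of the electron-rich 1,1-disubstituted alkene; the enone alkene and its methyl are deactivated and C7 is not touched.

Step 2
Reactants: 2 (R)-10-hydroxycarvone
Product: 3 10-O-TBS ether of 10-hydroxycarvone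
Conditions: TBSCl, imidazole, DMF, 0 °C to rt
Reagents that add atoms: tert-butyldimethylsilyl chloride (CC(C)(C)[Si](C)(C)Cl)
Why: Standard silylation of a primary alcohol; the ether has to last until step 20.

Step 3
Reactants: 3 10-O-TBS ether of 10-hydroxycarvone
Product: 5 6β-bromo enone (bromine trans to the C7 group), via silyl dienol ether 4 (not isolated)
Conditions: LiN(iPr)2, Me3SiCl, THF, −78 °C; then N-bromosuccinimide, THF, −78 °C
Reagents that add atoms: N-bromosuccinimide (O=C1CCC(=O)N1Br)
Why: Kinetic deprotonation of the enone occurs at the α' carbon C6 and is trapped as the cross-conjugated silyl dienol ether; bromination of the silyl enol ether then enters C6 anti to the neighbouring C7 substituent.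

Step 4
Reactants: 5 6β-bromo enone
Product: 7 5α,6α-oxirane (vinyl oxirane cis to the C7 group), via trans bromohydrin 6 (not isolated)
Conditions: NaBH4, CeCl3·7H2O, MeOH, −78 to 0 °C; then K2CO3, MeOH, rt
Reagents that add atoms: none
Why: Luche 1,2-reduction delivers hydride axially, as in the reduction of carvone to cis-carveol, so the hydroxyl is α and trans to bromine; the trans halohydrin closes under mild base (intramolecular Williamson reaction) with inversion at C6.

Step 5
Reactants: 7 5α,6α-oxirane
Product: 8 5β-PMB ether 6α-alcohol
Conditions: 4-methoxybenzyl alcohol, Yb(OTf)3 (cat.), CH2Cl2, 0 °C to rt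
Reagents that add atoms: 4-methoxybenzyl alcohol (COc1ccc(CO)cc1)
Why: Lewis-acid-catalysed alcoholysis of a vinyl oxirane takes place at the allylic carbon C5 with inversion, which puts the ether on the β face and frees the C6 hydroxyl on the α face; the trans-diol of the target is thus formed with its two oxygens already differentiated.

Step 6
Reactants: 8 5β-PMB ether 6α-alcohol
Product: 9 3a,4α-epoxide of 8
Conditions: mCPBA, NaHCO3, CH2Cl2, 0 °C
Reagents that add atoms: 3-chloroperbenzoic acid (OOC(=O)c1cccc(Cl)c1)
Why: Prilezhaev epoxidation prefers the trisubstituted ring alkene over the 1,1-disubstituted alkene with its allylic silyloxy group; it occurs anti to the pseudoaxial allylic C5 ether and syn to the homoallylic C6 hydroxyl, both of which point to the α face.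

Step 7
Reactants: 9 3a,4α-epoxide
Product: 11 tertiary allylic alcohol (4α,6α-diol with C3a=C7a), via hydroxy selenide 10 (not isolated)
Conditions: PhSeSePh, NaBH4, EtOH, rt to 60 °C; then 30% H2O2, THF, 0 °C to rt
Reagents that add atoms: none
Why: Selenolate opens the oxirane at the less substituted C3a with inversion; oxidation to the selenoxide and syn elimination, which can only use a hydrogen on C7a, moves the alkene to C3a=C7a and leaves the tertiary C4 hydroxyl on the α face (epoxide to allylic alcohol isomerisation).

Step 8
Reactants: 11 tertiary allylic alcohol (4α,6α-diol); 12 (E)-3-methylpent-2-enoic acid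
Product: 13 6α-(E)-3-methylpent-2-enoate with free tertiary C4 alcohol
Conditions: DCC, DMAP (cat.), CH2Cl2, 0 °C to rt
Reagents that add atoms: none
Why: Steglich esterification acylates the secondary C6 hydroxyl and leaves the tertiary allylic alcohol alone; the final C6 ester is installed here so that this hydroxyl needs no protecting group and cannot lactonise onto C10 later.

Step 9
Reactants: 13 6α-ester tertiary allylic alcohol; 14 trimethyl orthoacetate
Product: 15 methyl ester with the C7a acetate chain on the α face and C4=C3a
Conditions: MeC(OMe)3 (excess), EtCO2H (cat.), 135 °C, sealed tube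
Reagents that add atoms: none
Why: Johnson–Claisen rearrangement: orthoester exchange gives a mixed ketene acetal whose [3,3] shift is suprafacial on the ring, so the C7a–C1 bond forms on the α face from which the C4–O bond leaves, cis to the C7 group, and the alkene returns to C4=C3a.

Step 10
Reactants: 15 methyl ester
Product: 16 carboxylic acid
Conditions: Me3SnOH, ClCH2CH2Cl, 80 °C; dilute HCl work-up
Reagents that add atoms: trimethyltin hydroxide (C[Sn](C)(C)O)
Why: Trimethyltin hydroxide hydrolyses the unhindered methyl ester selectively; the hindered, conjugated secondary ester on C6 is left intact.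

Step 11
Reactants: 16 carboxylic acid
Product: 18 N-acyl (R)-4-benzyl-2-oxazolidinone, via mixed pivalic anhydride 17 (not isolated)
Conditions: t-BuCOCl, Et3N, THF, −20 °C; then (R)-4-benzyl-2-oxazolidinone, LiCl, −20 °C to rt
Reagents that add atoms: (R)-4-benzyl-2-oxazolidinone (O=C1N[C@H](Cc2ccccc2)CO1)
Why: N-acylation through the mixed anhydride, which is attacked at its less hindered carbonyl, installs the auxiliary for the aldol.

Step 12
Reactants: 18 N-acyl oxazolidinone; 19 acetaldehyde
Product: 21 syn-aldol adduct (C1 R and C1' S), via dibutylboron (Z)-enolate 20 (not isolated)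
Conditions: Bu2BOTf, iPr2NEt, CH2Cl2, −78 to 0 °C; then MeCHO, −78 to 0 °C; H2O2, pH 7 buffer, MeOH, 0 °C
Reagents that add atoms: none
Why: Evans syn-aldol: the (Z)-boron enolate reacts through a closed chair transition state on the face away from the benzyl group of the (R)-auxiliary, which sets C1 (R) and C1' (S) together under reagent control, independent of the crowded C7a centre.

Step 13
Reactants: 21 syn-aldol adduct
Product: 22 C1' TBS ether
Conditions: TBSOTf, 2,6-lutidine, CH2Cl2, −78 to 0 °C
Reagents that add atoms: tert-butyldimethylsilyl triflate (CC(C)(C)[Si](C)(C)OS(=O)(=O)C(F)(F)F)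
Why: Silyl triflate silylation of the hindered secondary alcohol; the ether blocks retro-aldol cleavage and β-elimination until step 26.

Step 14
Reactants: 22 C1' TBS ether
Product: 23 carboxylic acid with C1 and C1' set
Conditions: LiOH, H2O2, THF/H2O, 0 °C; then aq. Na2SO3, dilute HCl
Reagents that add atoms: hydrogen peroxide (OO)
Why: Lithium hydroperoxide attacks the exocyclic imide carbonyl selectively and leaves C1 and the hindered C6 ester intact; the auxiliary is recovered.

Step 15
Reactants: 23 carboxylic acid
Product: 24 C11 allylic alcohol (hydroxy acid)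
Conditions: SeO2 (cat.), t-BuOOH, CH2Cl2, rt
Reagents that add atoms: tert-butyl hydroperoxide (CC(C)(C)OO)
Why: SeO2 allylic oxidation of the trisubstituted alkene follows the usual rule (reaction at the more substituted end, CH3 before the oxygenated CH of C5) and gives the primary allylic alcohol; it is run before the β-keto ester exists because active methylene groups are oxidised by SeO2.

Step 16
Reactants: 24 C11 allylic alcohol (hydroxy acid); 25 potassium methyl malonate
Product: 27 β-keto methyl ester with free C11 alcohol, via acyl imidazolide 26 (not isolated)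
Conditions: carbonyldiimidazole (1.05 equiv), THF, 0 °C to rt; then KO2CCH2CO2Me, MgCl2, Et3N, THF, rt to 40 °C
Reagents that add atoms: none
Why: Masamune homologation: the acid reacts with carbonyldiimidazole faster than the alcohol, and the acyl imidazolide C-acylates the magnesium enolate of the malonate half ester with loss of CO2 under nearly neutral conditions that do not epimerise C1.

Step 17
Reactants: 27 β-keto methyl ester with free C11 alcohol
Product: 28 allylic methyl carbonate (precursor of the key step)
Conditions: ClCO2Me, pyridine, CH2Cl2, 0 °C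
Reagents that add atoms: methyl chloroformate (COC(=O)Cl)
Why: Chloroformate acylation of the primary allylic alcohol gives the ionisable carbonate; the β-keto ester is not acylated under pyridine at 0 °C.

Step 18
Reactants: 28 allylic methyl carbonate
Product: 29 cis-hydrindan-2-one 3-carboxylate with C4 methylene
Conditions: Pd(PPh3)4 (5 mol %), THF (0.01 M), 25 to 40 °C
Reagents that add atoms: none
Why: Zerovalent palladium ionises the primary allylic carbonate to a π-allyl complex of divalent palladium that spans C11, C4 and C3a; the methyl carbonate anion loses CO2 and the methoxide formed deprotonates the β-keto ester at C3. The soft enolate attacks the ring terminus C3a on the face opposite the metal (Tsuji–Trost allylic alkylation), which forms C3–C3a and returns the alkene to the exocyclic C4=C11 position. The closest known reaction type is the palladium-catalysed cyclisation of 3-oxoalkanoates carrying an allylic leaving group to 2-alkoxycarbonyl-3-vinylcyclopentanones. Ring B closes as a five-membered ring in the exo mode, with the allyl unit outside the new ring; attack at C11 would need a seven-membered ring. The new stereocentre C3a is controlled by the three-atom tether from C7a, which can reach C3a only on the α face, so H3a and H7a end up cis; palladium reaches the β face by π–σ–π exchange through the unsubstituted C11 terminus. The step needs C- over O-alkylation (a doubly stabilised carbon nucleophile, as in the precedent), reaction at C3 and not at C1 (only C3 is doubly activated), and ionisation of the carbonate alone (the oxygens on C5 and C10 are ethers and the C6 ester is not allylic). The configuration at C3 is of no consequence.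

Step 19
Reactants: 29 cis-hydrindan-2-one 3-carboxylate
Product: 30 cis-hydrindan-2-one
Conditions: LiCl, H2O, DMSO, 130 °C
Reagents that add atoms: none
Why: Krapcho dealkoxycarbonylation (chloride attack on the ester methyl, then loss of CO2) is neutral, so C1 and the β-silyloxy ketone are not exposed to base; any loss of the primary allylic silyl ether at this temperature is harmless because it is removed next.

Step 20
Reactants: 30 cis-hydrindan-2-one
Product: 31 C10 allylic alcohol
Conditions: HF·pyridine, pyridine, THF, 0 °C
Reagents that add atoms: none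
Why: Buffered HF·pyridine cleaves the primary allylic silyl ether much faster than the hindered secondary one on C1'.

Step 21
Reactants: 31 C10 allylic alcohol
Product: 32 (8R)-epoxy alcohol
Conditions: Ti(OiPr)4 (cat.), D-(−)-diethyl tartrate (cat.), t-BuOOH, 4 Å molecular sieves, CH2Cl2, −20 °C
Reagents that add atoms: tert-butyl hydroperoxide (CC(C)(C)OO)
Why: Sharpless asymmetric epoxidation acts only on the allylic alcohol; with D-(−)-diethyl tartrate the oxygen is delivered to the face of the 2-substituted allyl alcohol that gives the (R)-epoxy alcohol, which is the C8 configuration of the target, and the C4 methylene, whose allylic oxygen is an ether, is not touched.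

Step 22
Reactants: 32 (8R)-epoxy alcohol
Product: 34 (8S)-glycidic acid, via epoxy aldehyde 33 (not isolated)
Conditions: TEMPO (cat.), PhI(OAc)2, CH2Cl2, rt; then NaClO2, NaH2PO4, 2-methyl-2-butene, t-BuOH/H2O, 0 °C to rt
Reagents that add atoms: sodium chlorite ([Na+].[O-]Cl=O)
Why: Oxoammonium oxidation to the aldehyde and Pinnick oxidation to the acid; C8 is quaternary and cannot epimerise (its descriptor changes only through priorities), and the C6 ester prevents lactol or lactone formation.

Step 23
Reactants: 34 (8S)-glycidic acid
Product: 35 methyl glycidate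
Conditions: Me3SiCHN2, toluene/MeOH, 0 °C
Reagents that add atoms: (trimethylsilyl)diazomethane (C[Si](C)(C)C=[N+]=[N-])
Why: Esterification with the diazoalkane is neutral and leaves the oxirane and the ketone alone.

Step 24
Reactants: 35 methyl glycidate
Product: 36 C5 allylic alcohol
Conditions: DDQ, CH2Cl2/pH 7 buffer, 0 °C to rt
Reagents that add atoms: none
Why: Oxidative cleavage of the 4-methoxybenzyl ether by DDQ (hydride abstraction, then hydrolysis of the oxocarbenium ion) frees only the C5 hydroxyl.

Step 25
Reactants: 36 C5 allylic alcohol; 37 (R)-2-methylbutanoic acid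
Product: 38 C5 (R)-2-methylbutanoate
Conditions: DCC, DMAP (cat.), CH2Cl2, 0 °C to rt
Reagents that add atoms: none
Why: Steglich esterification with the enantiopure acid; a low loading of DMAP at 0 °C keeps the α-stereocentre of the acyl group intact.

Step 26
Reactants: 38 C5 (R)-2-methylbutanoate
Product: 39 C1' alcohol
Conditions: HF·pyridine, THF, 0 °C to rt
Reagents that add atoms: none
Why: Acidic fluoride removes the last silyl ether without base, so the β-hydroxy ketone neither eliminates nor undergoes retro-aldol cleavage.

Step 27
Reactants: 39 C1' alcohol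
Product: 40 target
Conditions: Ac2O, pyridine, DMAP (cat.), CH2Cl2, 0 °C
Reagents that add atoms: acetic anhydride (CC(=O)OC(C)=O)
Why: Acetylation under pyridine at 0 °C completes the target; the base-sensitive β-acetoxy ketone is formed only in the last step.

## Compound list

1 | (R)-(−)-carvone, (5R)-2-methyl-5-(prop-1-en-2-yl)cyclohex-2-en-1-one | CC1=CC[C@@H](C(C)=C)CC1=O | starting material
2 | (R)-10-hydroxycarvone, (5R)-5-(3-hydroxyprop-1-en-2-yl)-2-methylcyclohex-2-en-1-one | CC1=CC[C@@H](C(=C)CO)CC1=O | intermediate
3 | 10-O-TBS ether of 2 | CC1=CC[C@@H](C(=C)CO[Si](C)(C)C(C)(C)C)CC1=O | intermediate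
4 | trimethylsilyl dienol ether of 3 (C5(OSiMe3)=C6, C4=C3a) | CC1=CC[C@@H](C(=C)CO[Si](C)(C)C(C)(C)C)C=C1O[Si](C)(C)C | intermediate (not isolated)
5 | 6β-bromo derivative of 3 (Br trans to the C7 group) | CC1=CC[C@@H](C(=C)CO[Si](C)(C)C(C)(C)C)[C@H](Br)C1=O | intermediate
6 | 5α-hydroxy-6β-bromo cyclohexene (trans bromohydrin) | CC1=CC[C@@H](C(=C)CO[Si](C)(C)C(C)(C)C)[C@H](Br)[C@H]1O | intermediate (not isolated)
7 | 5α,6α-oxirane with C4=C3a alkene | CC1=CC[C@@H](C(=C)CO[Si](C)(C)C(C)(C)C)[C@@H]2[C@H]1O2 | intermediate
8 | 5β-(4-methoxybenzyloxy) 6α-alcohol | CC1=CC[C@@H](C(=C)CO[Si](C)(C)C(C)(C)C)[C@@H](O)[C@@H]1OCc2ccc(OC)cc2 | intermediate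
9 | 3a,4α-epoxide of 8 (4β-methyl) | C[C@]12O[C@H]1C[C@@H](C(=C)CO[Si](C)(C)C(C)(C)C)[C@@H](O)[C@@H]2OCc3ccc(OC)cc3 | intermediate
10 | 3aβ-phenylselanyl 4α,6α-diol | C[C@]1(O)[C@H]([Se]c2ccccc2)C[C@@H](C(=C)CO[Si](C)(C)C(C)(C)C)[C@@H](O)[C@@H]1OCc3ccc(OC)cc3 | intermediate (not isolated)
11 | 4α,6α-diol with C3a=C7a alkene (tertiary allylic alcohol) | C[C@]1(O)C=C[C@@H](C(=C)CO[Si](C)(C)C(C)(C)C)[C@@H](O)[C@@H]1OCc2ccc(OC)cc2 | intermediate
12 | (E)-3-methylpent-2-enoic acid | OC(=O)/C=C(\C)CC | starting material
13 | 6α-(E)-3-methylpent-2-enoate of 11 | C[C@]1(O)C=C[C@@H](C(=C)CO[Si](C)(C)C(C)(C)C)[C@@H](OC(=O)/C=C(\C)CC)[C@@H]1OCc2ccc(OC)cc2 | intermediate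
14 | trimethyl orthoacetate | CC(OC)(OC)OC | starting material
15 | methyl ester, C7a α-CH2CO2Me, C4(CH3)=C3a | CC1=C[C@@H](CC(=O)OC)[C@@H](C(=C)CO[Si](C)(C)C(C)(C)C)[C@@H](OC(=O)/C=C(\C)CC)[C@@H]1OCc2ccc(OC)cc2 | intermediate
16 | carboxylic acid from 15 | CC1=C[C@@H](CC(=O)O)[C@@H](C(=C)CO[Si](C)(C)C(C)(C)C)[C@@H](OC(=O)/C=C(\C)CC)[C@@H]1OCc2ccc(OC)cc2 | intermediate
17 | mixed pivalic anhydride of 16 | CC1=C[C@@H](CC(=O)OC(=O)C(C)(C)C)[C@@H](C(=C)CO[Si](C)(C)C(C)(C)C)[C@@H](OC(=O)/C=C(\C)CC)[C@@H]1OCc2ccc(OC)cc2 | intermediate (not isolated)
18 | N-acyl (R)-4-benzyl-2-oxazolidinone | CC1=C[C@@H](CC(=O)N2[C@H](Cc3ccccc3)COC2=O)[C@@H](C(=C)CO[Si](C)(C)C(C)(C)C)[C@@H](OC(=O)/C=C(\C)CC)[C@@H]1OCc4ccc(OC)cc4 | intermediate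
19 | acetaldehyde | CC=O | starting material
20 | dibutylboron (Z)-enolate of 18 | CC1=C[C@@H](/C=C(\OB(CCCC)CCCC)N2[C@H](Cc3ccccc3)COC2=O)[C@@H](C(=C)CO[Si](C)(C)C(C)(C)C)[C@@H](OC(=O)/C=C(\C)CC)[C@@H]1OCc4ccc(OC)cc4 | intermediate (not isolated)
21 | syn-aldol adduct, C1 (R), C1' (S) | CC1=C[C@@H]([C@H]([C@H](C)O)C(=O)N2[C@H](Cc3ccccc3)COC2=O)[C@@H](C(=C)CO[Si](C)(C)C(C)(C)C)[C@@H](OC(=O)/C=C(\C)CC)[C@@H]1OCc4ccc(OC)cc4 | intermediate
22 | C1' TBS ether of 21 | CC1=C[C@@H]([C@H]([C@H](C)O[Si](C)(C)C(C)(C)C)C(=O)N2[C@H](Cc3ccccc3)COC2=O)[C@@H](C(=C)CO[Si](C)(C)C(C)(C)C)[C@@H](OC(=O)/C=C(\C)CC)[C@@H]1OCc4ccc(OC)cc4 | intermediate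
23 | carboxylic acid (C2) with C1 (R), C1' (S)-OTBS | CC1=C[C@@H]([C@H]([C@H](C)O[Si](C)(C)C(C)(C)C)C(=O)O)[C@@H](C(=C)CO[Si](C)(C)C(C)(C)C)[C@@H](OC(=O)/C=C(\C)CC)[C@@H]1OCc2ccc(OC)cc2 | intermediate
24 | C11 allylic alcohol of 23 | OCC1=C[C@@H]([C@H]([C@H](C)O[Si](C)(C)C(C)(C)C)C(=O)O)[C@@H](C(=C)CO[Si](C)(C)C(C)(C)C)[C@@H](OC(=O)/C=C(\C)CC)[C@@H]1OCc2ccc(OC)cc2 | intermediate
25 | potassium methyl malonate | [K+].[O-]C(=O)CC(=O)OC | starting material
26 | acyl imidazolide of 24 | OCC1=C[C@@H]([C@H]([C@H](C)O[Si](C)(C)C(C)(C)C)C(=O)n2ccnc2)[C@@H](C(=C)CO[Si](C)(C)C(C)(C)C)[C@@H](OC(=O)/C=C(\C)CC)[C@@H]1OCc3ccc(OC)cc3 | intermediate (not isolated)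
27 | β-keto methyl ester with free C11 alcohol | OCC1=C[C@@H]([C@H]([C@H](C)O[Si](C)(C)C(C)(C)C)C(=O)CC(=O)OC)[C@@H](C(=C)CO[Si](C)(C)C(C)(C)C)[C@@H](OC(=O)/C=C(\C)CC)[C@@H]1OCc2ccc(OC)cc2 | intermediate
28 | C11 methyl carbonate of 27 | COC(=O)OCC1=C[C@@H]([C@H]([C@H](C)O[Si](C)(C)C(C)(C)C)C(=O)CC(=O)OC)[C@@H](C(=C)CO[Si](C)(C)C(C)(C)C)[C@@H](OC(=O)/C=C(\C)CC)[C@@H]1OCc2ccc(OC)cc2 | intermediate
29 | cis-hydrindan-2-one 3-carboxylate (3aβ-H, 7aβ-H, C4 methylene; C3 undefined) | C=C1[C@H]2C(C(=O)OC)C(=O)[C@@H]([C@H](C)O[Si](C)(C)C(C)(C)C)[C@H]2[C@@H](C(=C)CO[Si](C)(C)C(C)(C)C)[C@@H](OC(=O)/C=C(\C)CC)[C@@H]1OCc3ccc(OC)cc3 | intermediate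
30 | cis-hydrindan-2-one | C=C1[C@H]2CC(=O)[C@@H]([C@H](C)O[Si](C)(C)C(C)(C)C)[C@H]2[C@@H](C(=C)CO[Si](C)(C)C(C)(C)C)[C@@H](OC(=O)/C=C(\C)CC)[C@@H]1OCc3ccc(OC)cc3 | intermediate
31 | C10 allylic alcohol | C=C1[C@H]2CC(=O)[C@@H]([C@H](C)O[Si](C)(C)C(C)(C)C)[C@H]2[C@@H](C(=C)CO)[C@@H](OC(=O)/C=C(\C)CC)[C@@H]1OCc3ccc(OC)cc3 | intermediate
32 | (8R)-epoxy alcohol | C=C1[C@H]2CC(=O)[C@@H]([C@H](C)O[Si](C)(C)C(C)(C)C)[C@H]2[C@@H]([C@@]3(CO)CO3)[C@@H](OC(=O)/C=C(\C)CC)[C@@H]1OCc4ccc(OC)cc4 | intermediate
33 | epoxy aldehyde | C=C1[C@H]2CC(=O)[C@@H]([C@H](C)O[Si](C)(C)C(C)(C)C)[C@H]2[C@@H]([C@@]3(C=O)CO3)[C@@H](OC(=O)/C=C(\C)CC)[C@@H]1OCc4ccc(OC)cc4 | intermediate (not isolated)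
34 | (8S)-glycidic acid | C=C1[C@H]2CC(=O)[C@@H]([C@H](C)O[Si](C)(C)C(C)(C)C)[C@H]2[C@@H]([C@@]3(C(=O)O)CO3)[C@@H](OC(=O)/C=C(\C)CC)[C@@H]1OCc4ccc(OC)cc4 | intermediate
35 | methyl (8S)-glycidate | C=C1[C@H]2CC(=O)[C@@H]([C@H](C)O[Si](C)(C)C(C)(C)C)[C@H]2[C@@H]([C@@]3(C(=O)OC)CO3)[C@@H](OC(=O)/C=C(\C)CC)[C@@H]1OCc4ccc(OC)cc4 | intermediate
36 | C5β allylic alcohol | C=C1[C@H]2CC(=O)[C@@H]([C@H](C)O[Si](C)(C)C(C)(C)C)[C@H]2[C@@H]([C@@]3(C(=O)OC)CO3)[C@@H](OC(=O)/C=C(\C)CC)[C@@H]1O | intermediate
37 | (R)-2-methylbutanoic acid | CC[C@@H](C)C(=O)O | starting material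
38 | C5β (R)-2-methylbutanoate | C=C1[C@H]2CC(=O)[C@@H]([C@H](C)O[Si](C)(C)C(C)(C)C)[C@H]2[C@@H]([C@@]3(C(=O)OC)CO3)[C@@H](OC(=O)/C=C(\C)CC)[C@@H]1OC(=O)[C@H](C)CC | intermediate
39 | C1' (S)-alcohol | C=C1[C@H]2CC(=O)[C@@H]([C@H](C)O)[C@H]2[C@@H]([C@@]3(C(=O)OC)CO3)[C@@H](OC(=O)/C=C(\C)CC)[C@@H]1OC(=O)[C@H](C)CC | intermediate
40 | target: 1α-[(S)-1-acetoxyethyl]-4-methylene-5β-[(R)-2-methylbutanoyloxy]-6α-[(E)-3-methylpent-2-enoyloxy]-7α-[(S)-2-(methoxycarbonyl)oxiran-2-yl]-3aβ,7aβ-hydrindan-2-one | C=C1[C@H]2CC(=O)[C@@H]([C@H](C)OC(C)=O)[C@H]2[C@@H]([C@@]3(C(=O)OC)CO3)[C@@H](OC(=O)/C=C(\C)CC)[C@@H]1OC(=O)[C@H](C)CC | target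

## Step count and weak points

Total: 27 steps. Longest linear sequence: 27 steps, from (R)-carvone **1**; the route is linear and the other starting materials enter as reagents.

**Step 18 (key step).** The carbonate sits on a crowded ring, so ionisation may be slow. The π-allyl complex may then lose a β-hydrogen to give a diene, or the enolate may alkylate on oxygen to give a cyclic enol ether. Fallback: from alcohol **27**, an Appel reaction (CBr4, PPh3) gives the allylic bromide F1. Cs2CO3 in MeCN then closes ring B by intramolecular SN2' alkylation of the β-keto ester at C3a. The five-membered SN2' mode is preferred over the seven-membered SN2 mode, and the tether again gives the cis fusion. The product is **29**.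

**Step 15.** The allylic oxidation may lose chemoselectivity: attack at the C8=C9 alkene beside the silyl ether, at the benzylic ether, or over-oxidation to the enal. Fallback: from acid **23**, the Masamune homologation of step 16 gives the methyl-substituted β-keto ester F2. Mn(OAc)3 with Cu(OAc)2 in acetic acid generates the C3 radical by oxidation with trivalent manganese. The radical adds 5-exo to C3a, and the tertiary C4 radical is oxidised by divalent copper to the less substituted, exocyclic alkene. This oxidative radical cyclisation forms the same bond and the same methylene from the methyl-bearing alkene, with the cis fusion set by the tether, and returns to the route at **29** without steps 15 to 18.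

**Step 9.** Under acid at 135 °C the tertiary allylic alcohol may ionise and dehydrate, or the rearrangement may be slow because the ketene acetal has to reach C7a past the cis C7 substituent. Fallback: from **13**, acetylation (Ac2O, DMAP, Et3N) gives the tertiary allylic acetate F3. Pd(PPh3)4 with sodium dimethyl malonate in THF gives the C7a malonate F4: ionisation and attack both occur with inversion, so the malonate enters at the less substituted terminus C7a on the α face. Krapcho removal of one ester (LiCl, wet DMSO) gives **15**.

**Step 3.** The α'-bromo enone may lose HBr and aromatise, or the side-chain alkene may be brominated. Fallback: from **3**, the silyl dienol ether **4** is oxidised with mCPBA (Rubottom oxidation, oxygen anti to the C7 group) to the 6β-hydroxy enone F5. MsCl and Et3N give the 6β-mesylate F6. The conditions of step 4 then give the hydroxy mesylate F7, which closes to oxirane **7**.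

## Further compounds

F1 | step 18 | C11 allylic bromide of the β-keto ester | BrCC1=C[C@@H]([C@H]([C@H](C)O[Si](C)(C)C(C)(C)C)C(=O)CC(=O)OC)[C@@H](C(=C)CO[Si](C)(C)C(C)(C)C)[C@@H](OC(=O)/C=C(\C)CC)[C@@H]1OCc2ccc(OC)cc2
F2 | step 15 | β-keto methyl ester with C4 methyl | CC1=C[C@@H]([C@H]([C@H](C)O[Si](C)(C)C(C)(C)C)C(=O)CC(=O)OC)[C@@H](C(=C)CO[Si](C)(C)C(C)(C)C)[C@@H](OC(=O)/C=C(\C)CC)[C@@H]1OCc2ccc(OC)cc2
F3 | step 9 | tertiary allylic acetate of 13 | C[C@]1(OC(C)=O)C=C[C@@H](C(=C)CO[Si](C)(C)C(C)(C)C)[C@@H](OC(=O)/C=C(\C)CC)[C@@H]1OCc2ccc(OC)cc2
F4 | step 9 | dimethyl malonate on C7a (α face), C4=C3a | CC1=C[C@@H](C(C(=O)OC)C(=O)OC)[C@@H](C(=C)CO[Si](C)(C)C(C)(C)C)[C@@H](OC(=O)/C=C(\C)CC)[C@@H]1OCc2ccc(OC)cc2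
F5 | step 3 | 6β-hydroxy enone | CC1=CC[C@@H](C(=C)CO[Si](C)(C)C(C)(C)C)[C@H](O)C1=O
F6 | step 3 | 6β-methanesulfonyloxy enone | CC1=CC[C@@H](C(=C)CO[Si](C)(C)C(C)(C)C)[C@H](OS(C)(=O)=O)C1=O
F7 | step 3 | 5α-hydroxy 6β-mesylate | CC1=CC[C@@H](C(=C)CO[Si](C)(C)C(C)(C)C)[C@H](OS(C)(=O)=O)[C@H]1O
A1 | alternative 1 | cyclopentane C6 aldehyde with isopropenyl group on C3a | CC(=C)[C@H]1C[C@@H](O[Si](C)(C)C(C)(C)C)[C@@H]([C@H](C)O[Si](C)(C)C(C)(C)C)[C@H]1[C@@H](C(=C)CO[Si](C)(C)C(C)(C)C)C=O
A2 | alternative 1 | cis-hydrindane C6 alcohol with C4 methylene | C=C1[C@H]2C[C@@H](O[Si](C)(C)C(C)(C)C)[C@@H]([C@H](C)O[Si](C)(C)C(C)(C)C)[C@H]2[C@@H](C(=C)CO[Si](C)(C)C(C)(C)C)[C@@H](O)C1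
A3 | alternative 2 | enyne: terminal alkyne chain on C7a of a cyclopentene (C2 configuration open) | C#C[C@@H](OCc1ccc(OC)cc1)[C@H](O[Si](C)(C)C(C)(C)C)[C@H]([C@@]2(CO[Si](C)(C)C(C)(C)C)CO2)[C@H]3C=CC(O[Si](C)(C)C(C)(C)C)[C@H]3[C@H](C)OC(C)=O
A4 | alternative 2 | cis-hydrindene with C4 methylene and C2 silyl enol ether | C=C1[C@H]2C=C(O[Si](C)(C)C(C)(C)C)[C@@H]([C@H](C)OC(C)=O)[C@H]2[C@@H]([C@@]3(CO[Si](C)(C)C(C)(C)C)CO3)[C@@H](O[Si](C)(C)C(C)(C)C)[C@@H]1OCc4ccc(OC)cc4
A5 | alternative 3 | cyclopentanone with 1-iodovinyl group on C3a and C5 aldehyde | C=C(I)[C@H]1CC(=O)[C@@H]([C@H](C)OC(C)=O)[C@H]1[C@@H](C(=C)CO[Si](C)(C)C(C)(C)C)[C@@H](O[Si](C)(C)C(C)(C)C)C=O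
A6 | alternative 3 | full skeleton as the C5 alcohol | C=C1[C@H]2CC(=O)[C@@H]([C@H](C)OC(C)=O)[C@H]2[C@@H](C(=C)CO[Si](C)(C)C(C)(C)C)[C@@H](O[Si](C)(C)C(C)(C)C)[C@@H]1O
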